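## Plan

- The retrosynthesis cuts O1–C2 first (Mitsunobu etherification), then O1–C8a and C4–C4a together (an aryne inserted into the acyl–oxygen bond of a β-silyloxy acid).
- Enabling feature: ring A carries O1 on C8a and the acyl carbon C4 on the neighbouring C4a, between the 5-methoxy and 8-prenyl groups. This is the pattern an acyl–O bond leaves when it adds across a C4a≡C8a aryne polarised by the 5-methoxy group.
- Forward: ring A is elaborated from symmetric 3,5-dimethoxyphenol (reverse-prenyl ether, Claisen; carbamate-directed silylation, triflation). The C2–C3–C4 chain is joined in the aryne step without ring closure, and the pyranone ring closes last.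
- Stereochemistry: C2 comes from commercial ethyl (R)-3-hydroxy-3-phenylpropanoate, carried as its TIPS ether and inverted once in the Mitsunobu closure to 2S.

Key step: step 9

Remark: flavanone numbering (O1, C2–C4, C4a, C5–C8, C8a) is used for ring atoms and prenyl means 3-methylbut-2-en-1-yl; phenoxide, carboxylate and ammonium salts of numbered compounds are not numbered separately, and 14 is assumed to be bought enantiopure.

## Route

Step 1
Reactants: 1 3,5-dimethoxyphenol; 2 3-chloro-3-methylbut-1-yne
Product: 3 1,3-dimethoxy-5-[(2-methylbut-3-yn-2-yl)oxy]benzene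
Conditions: CuCl2·2H2O (cat.), DBU, MeCN, 0 °C
Reagents that add atoms: none
Why: Copper-catalysed O-propargylation of the phenoxide with a tertiary propargylic chloride (Williamson-type etherification through a copper-stabilised propargyl cation equivalent) should give the hindered aryl ether without C-alkylation.

Step 2
Reactants: 3 1,3-dimethoxy-5-[(2-methylbut-3-yn-2-yl)oxy]benzene
Product: 4 1,3-dimethoxy-5-[(2-methylbut-3-en-2-yl)oxy]benzene
Conditions: H2 (1 atm), Lindlar catalyst, quinoline, EtOAc, rt
Reagents that add atoms: none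
Why: Lindlar semihydrogenation should stop at the terminal alkene because the poisoned palladium reduces the alkyne much faster than the olefin and does not touch the aryl ether.

Step 3
Reactants: 4 1,3-dimethoxy-5-[(2-methylbut-3-en-2-yl)oxy]benzene
Product: 6 3,5-dimethoxy-2-prenylphenol, via Claisen dienone 5 (not isolated)
Conditions: PhNEt2, 130 °C
Reagents that add atoms: none
Why: The aromatic Claisen rearrangement ([3,3]-sigmatropic shift, then tautomerisation of dienone 5) turns the reverse-prenyl ether into the linear ortho-prenyl phenol; both ortho positions are equivalent by symmetry and the basic solvent suppresses acid-catalysed chroman formation.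

Step 4
Reactants: 6 3,5-dimethoxy-2-prenylphenol
Product: 7 3,5-dimethoxy-2-prenylphenyl N-isopropylcarbamate
Conditions: iPrNCO, Et3N (cat.), CH2Cl2, rt
Reagents that add atoms: isopropyl isocyanate, CC(C)N=C=O
Why: Amine-catalysed addition of the phenol to the isocyanate (carbamoylation) installs a strong ortho-directing group that can later be removed with mild base.

Step 5
Reactants: 7 3,5-dimethoxy-2-prenylphenyl N-isopropylcarbamate
Product: 11 3,5-dimethoxy-2-prenyl-6-(trimethylsilyl)phenyl N-isopropylcarbamate, via N-silyl carbamate 8 (not isolated), via aryllithium 9 (not isolated), via bis-silyl carbamate 10 (not isolated)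
Conditions: TMSOTf, TMEDA, Et2O, 0 °C → rt; n-BuLi (2 equiv), TMEDA, −78 °C; TMSCl, −78 °C → rt; aq. NH4Cl
Reagents that add atoms: chlorotrimethylsilane, C[Si](C)(C)Cl; trimethylsilyl triflate, C[Si](C)(C)OS(=O)(=O)C(F)(F)F (its silyl group stays only in intermediates 8–10)
Why: Directed ortho-metalation: after in situ N-silylation the carbamate and the flanking methoxy group together direct butyllithium to the only ring C–H lying between two oxygen substituents, and TMSCl traps the aryllithium; the benzylic CH2 of the twisted prenyl group is poorly aligned for lateral deprotonation at −78 °C.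

Step 6
Reactants: 11 3,5-dimethoxy-2-prenyl-6-(trimethylsilyl)phenyl N-isopropylcarbamate
Product: 13 3,5-dimethoxy-2-prenyl-6-(trimethylsilyl)phenyl trifluoromethanesulfonate, via silyl phenol 12 (not isolated)
Conditions: Et2NH, DBU, MeCN, 40 °C; then PhNTf2, rt
Reagents that add atoms: N-phenylbis(trifluoromethanesulfonimide), O=S(=O)(N(c1ccccc1)S(=O)(=O)C(F)(F)F)C(F)(F)F
Why: Base-induced E1cB cleavage of the N–H carbamate (the isocyanate is trapped by diethylamine as a urea) frees the phenoxide, which is triflated in the same pot (O-sulfonylation) by a mild reagent that spares the electron-rich aryl–silicon bond and the prenyl alkene.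

Step 7
Reactants: 14 ethyl (R)-3-hydroxy-3-phenylpropanoate
Product: 15 ethyl (R)-3-phenyl-3-(triisopropylsilyloxy)propanoate
Conditions: TIPSOTf, 2,6-lutidine, CH2Cl2, 0 °C → rt
Reagents that add atoms: triisopropylsilyl triflate, CC(C)[Si](OS(=O)(=O)C(F)(F)F)(C(C)C)C(C)C
Why: O-Silylation of the secondary benzylic alcohol with a silyl triflate and a hindered pyridine base forms the silyl ether without touching the stereocentre.

Step 8
Reactants: 15 ethyl (R)-3-phenyl-3-(triisopropylsilyloxy)propanoate
Product: 16 (R)-3-phenyl-3-(triisopropylsilyloxy)propanoic acid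
Conditions: LiOH·H2O, THF/MeOH/H2O, 0 °C → rt; then 1 M HCl to pH 3
Reagents that add atoms: lithium hydroxide, [Li+].[OH-]
Why: Ester saponification should proceed cleanly because the TIPS ether is stable to hydroxide and is too poor a leaving group for E1cB elimination at this temperature.

Step 9
Reactants: 13 3,5-dimethoxy-2-prenyl-6-(trimethylsilyl)phenyl trifluoromethanesulfonate; 16 (R)-3-phenyl-3-(triisopropylsilyloxy)propanoic acid
Product: 19 (R)-1-[2-hydroxy-4,6-dimethoxy-3-prenylphenyl]-3-phenyl-3-(triisopropylsilyloxy)propan-1-one, via aryne 17 (not isolated), via aryl anion ester 18 (not isolated)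
Conditions: 13 (1.5 equiv), CsF (4 equiv), THF, sealed tube, 90 °C (raised towards 125 °C only if conversion stalls); aq. NH4Cl
Reagents that add atoms: none
Why: Fluoride attacks the trimethylsilyl group of 13 and the ortho triflate leaves, giving aryne 17 (C4a≡C8a); the cesium carboxylate of 16 then adds through oxygen at C8a, the terminus remote from the 5-methoxy group, because the aryne is distorted so that C8a is the more electrophilic carbon and the carbanion developing at C4a is stabilised inductively by the adjacent C5–O bond. Aryl anion 18 attacks its own ester carbonyl through a four-membered transition state and the tetrahedral intermediate collapses with C–O cleavage (an anionic ortho-Fries-type O-to-C acyl shift), so that O1–C8a and C4–C4a are formed and the former carboxyl oxygen becomes the C8a phenoxide. The closest known reaction type is the fluoride-induced insertion of arynes into the C–O bond of carboxylic acids, which gives ortho-hydroxyaryl ketones from aromatic and aliphatic acids alike. No ring closes and no stereocentre is created; the carbinol centre is a spectator that is not α to the carbonyl and can be lost only by β-elimination. Three selectivities are needed: regiochemistry (the 5-methoxy group should outweigh the weak opposing effects of the 7-methoxy and 8-prenyl groups, as in 3,5-dimethoxybenzyne), acyl shift over protonation of 18 (aprotic THF, heat, the acid buffered as its cesium salt by excess CsF), and no E1cB loss of silanolate (the TIPS ether is a poor, fluoride-resistant leaving group and the product sits as a phenoxide, a vinylogous carboxylate of low α-acidity).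

Step 10
Reactants: 19 (R)-1-[2-hydroxy-4,6-dimethoxy-3-prenylphenyl]-3-phenyl-3-(triisopropylsilyloxy)propan-1-one
Product: 20 (R)-3-hydroxy-1-[2-hydroxy-4,6-dimethoxy-3-prenylphenyl]-3-phenylpropan-1-one
Conditions: HF·pyridine, pyridine, THF, 0 °C → rt
Reagents that add atoms: none
Why: Desilylation with buffered HF cleaves the Si–O bond without ever forming the free alkoxide, so retro-aldol cleavage, E1cB dehydration and acid cyclisation of the prenyl phenol should all be avoided and the carbinol centre stays R.

Step 11
Reactants: 20 (R)-3-hydroxy-1-[2-hydroxy-4,6-dimethoxy-3-prenylphenyl]-3-phenylpropan-1-one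
Product: 22 (2S)-5,7-dimethoxy-8-prenyl-2-phenylchroman-4-one (candidone), via alkoxyphosphonium phenoxide 21 (not isolated)
Conditions: PPh3, DIAD, THF, 0 °C → rt
Reagents that add atoms: none
Why: Intramolecular Mitsunobu etherification: the hydrogen-bonded phenol protonates the betaine, the carbinol is activated as alkoxyphosphonium 21 and the phenoxide displaces it in a 6-exo-tet SN2 closure with inversion, converting the R carbinol into the 2S centre.

## Compound list

1 | 3,5-dimethoxyphenol | COc1cc(O)cc(OC)c1 | starting material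
2 | 3-chloro-3-methylbut-1-yne | CC(C)(Cl)C#C | starting material
3 | 1,3-dimethoxy-5-[(2-methylbut-3-yn-2-yl)oxy]benzene | COc1cc(OC)cc(OC(C)(C)C#C)c1 | intermediate
4 | 1,3-dimethoxy-5-[(2-methylbut-3-en-2-yl)oxy]benzene | COc1cc(OC)cc(OC(C)(C)C=C)c1 | intermediate
5 | 3,5-dimethoxy-6-prenylcyclohexa-2,4-dien-1-one | O=C1C=C(OC)C=C(OC)C1CC=C(C)C | intermediate (not isolated)
6 | 3,5-dimethoxy-2-prenylphenol | COc1cc(O)c(CC=C(C)C)c(OC)c1 | intermediate
7 | 3,5-dimethoxy-2-prenylphenyl N-isopropylcarbamate | COc1cc(OC(=O)NC(C)C)c(CC=C(C)C)c(OC)c1 | intermediate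
8 | 3,5-dimethoxy-2-prenylphenyl N-isopropyl-N-(trimethylsilyl)carbamate | COc1cc(OC(=O)N(C(C)C)[Si](C)(C)C)c(CC=C(C)C)c(OC)c1 | intermediate (not isolated)
9 | [2-(N-isopropyl-N-trimethylsilylcarbamoyloxy)-4,6-dimethoxy-3-prenylphenyl]lithium | COc1cc(OC)c(CC=C(C)C)c(OC(=O)N(C(C)C)[Si](C)(C)C)c1[Li] | intermediate (not isolated)
10 | 3,5-dimethoxy-2-prenyl-6-(trimethylsilyl)phenyl N-isopropyl-N-(trimethylsilyl)carbamate | COc1cc(OC)c(CC=C(C)C)c(OC(=O)N(C(C)C)[Si](C)(C)C)c1[Si](C)(C)C | intermediate (not isolated)
11 | 3,5-dimethoxy-2-prenyl-6-(trimethylsilyl)phenyl N-isopropylcarbamate | COc1cc(OC)c(CC=C(C)C)c(OC(=O)NC(C)C)c1[Si](C)(C)C | intermediate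
12 | 3,5-dimethoxy-2-prenyl-6-(trimethylsilyl)phenol | COc1cc(OC)c(CC=C(C)C)c(O)c1[Si](C)(C)C | intermediate (not isolated)
13 | 3,5-dimethoxy-2-prenyl-6-(trimethylsilyl)phenyl trifluoromethanesulfonate | COc1cc(OC)c([Si](C)(C)C)c(OS(=O)(=O)C(F)(F)F)c1CC=C(C)C | intermediate
14 | ethyl (R)-3-hydroxy-3-phenylpropanoate | CCOC(=O)C[C@@H](O)c1ccccc1 | starting material
15 | ethyl (R)-3-phenyl-3-(triisopropylsilyloxy)propanoate | CCOC(=O)C[C@@H](O[Si](C(C)C)(C(C)C)C(C)C)c1ccccc1 | intermediate
16 | (R)-3-phenyl-3-(triisopropylsilyloxy)propanoic acid | OC(=O)C[C@@H](O[Si](C(C)C)(C(C)C)C(C)C)c1ccccc1 | intermediate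
17 | 1,2-didehydro-3,5-dimethoxy-6-prenylbenzene (aryne) | COC1=C(CC=C(C)C)C#CC(OC)=C1 | intermediate (not isolated)
18 | cesium 2-[(R)-3-phenyl-3-(triisopropylsilyloxy)propanoyloxy]-4,6-dimethoxy-3-prenylbenzen-1-ide | COc1cc(OC)[c-]c(OC(=O)C[C@@H](O[Si](C(C)C)(C(C)C)C(C)C)c2ccccc2)c1CC=C(C)C.[Cs+] | intermediate (not isolated)
19 | (R)-1-[2-hydroxy-4,6-dimethoxy-3-prenylphenyl]-3-phenyl-3-(triisopropylsilyloxy)propan-1-one | COc1cc(OC)c(C(=O)C[C@@H](O[Si](C(C)C)(C(C)C)C(C)C)c2ccccc2)c(O)c1CC=C(C)C | intermediate
20 | (R)-3-hydroxy-1-[2-hydroxy-4,6-dimethoxy-3-prenylphenyl]-3-phenylpropan-1-one | COc1cc(OC)c(C(=O)C[C@@H](O)c2ccccc2)c(O)c1CC=C(C)C | intermediate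
21 | (R)-[3-(4,6-dimethoxy-2-oxido-3-prenylphenyl)-3-oxo-1-phenylpropoxy]triphenylphosphonium (zwitterion) | COc1cc(OC)c(C(=O)C[C@@H](O[P+](c2ccccc2)(c2ccccc2)c2ccccc2)c2ccccc2)c([O-])c1CC=C(C)C | intermediate (not isolated)
22 | (2S)-5,7-dimethoxy-8-prenyl-2-phenylchroman-4-one, candidone | COc1cc(OC)c2c(c1CC=C(C)C)O[C@H](c1ccccc1)CC2=O | target

## Step count and risks

Total steps: 11. Longest linear sequence: 9 steps (steps 1–6, then 9–11); the acid branch (steps 7–8) joins at step 9.

**Step 9 (aryne insertion).** The aryl anion may be protonated before the acyl shift, so that the reaction stops at the aryl ester. The carboxylate may add partly at C4a. Hot fluoride may also strip the silyl ether or trigger β-elimination, which would destroy the stereocentre.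
Fallback, setting out from 7 and 16 and returning at 19: the C4–C4a bond is made by directed metalation and Weinreb acylation, and O1 is kept from the phenol.
- Acid 16 would be coupled with N,O-dimethylhydroxylamine hydrochloride (EDCI, iPr2NEt, CH2Cl2) to give (R)-N-methoxy-N-methyl-3-phenyl-3-(triisopropylsilyloxy)propanamide F1.
- Carbamate 7 would be N-silylated and lithiated exactly as in step 5 to aryllithium 9, which should add to F1 at −78 °C to give the lithium hemiaminal F2.
- Aqueous NH4Cl should collapse this adduct and remove the N-silyl group, giving 3,5-dimethoxy-2-prenyl-6-[(R)-3-phenyl-3-(triisopropylsilyloxy)propanoyl]phenyl N-isopropylcarbamate F3.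
- Diethylamine in MeCN at rt should then cleave the carbamate, the ortho-acyl phenoxide being a good leaving group, and deliver 19 without fluoride or heat.

**Step 5 (directed silylation).** Deprotonation at the benzylic/allylic CH2 of the prenyl group (lateral lithiation) may compete with ring lithiation, or the carbamoyl group may migrate to carbon before the silyl quench.
Fallback, setting out from 1 and returning at 12 (then isolated and triflated with PhNTf2/DBU as in the second half of step 6 to give 13): the order is reversed so that no alkene is present during lithiation.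
- Phenol 1 would be carbamoylated (iPrNCO, Et3N) to 3,5-dimethoxyphenyl N-isopropylcarbamate F4.
- The step 5 protocol, through the N-silyl carbamate F5, the aryllithium F6 and the bis-silyl carbamate F7, should give 3,5-dimethoxy-2-(trimethylsilyl)phenyl N-isopropylcarbamate F8.
- Et2NH/DBU in MeCN should release 3,5-dimethoxy-2-(trimethylsilyl)phenol F9.
- Copper-catalysed etherification with 2 (DBU, MeCN, 0 °C) should give 1,5-dimethoxy-3-[(2-methylbut-3-yn-2-yl)oxy]-2-(trimethylsilyl)benzene F10.
- Lindlar semihydrogenation should give 1,5-dimethoxy-3-[(2-methylbut-3-en-2-yl)oxy]-2-(trimethylsilyl)benzene F11.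
- Claisen rearrangement in PhNEt2 at 130 °C, through 3,5-dimethoxy-6-prenyl-2-(trimethylsilyl)cyclohexa-2,4-dien-1-one F12, can only go into the single free ortho position and should give 12.

**Step 11 (Mitsunobu closure).** The alkoxyphosphonium ion may lose a proton α to the ketone instead of being displaced, and the resulting chalcone would reclose without facial control. The benzylic centre may also ionise. Either process erodes the enantiomeric purity.
Fallback, setting out from 13 and returning at 22: the stereocentre is set by a catalyst instead of by inversion.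
- Triflate 13 and acetic acid under the step 9 conditions (CsF, THF, 125 °C; aryne 17, then cesium 2-acetoxy-4,6-dimethoxy-3-prenylbenzen-1-ide F13) should give 1-[2-hydroxy-4,6-dimethoxy-3-prenylphenyl]ethan-1-one F14; this partner has nothing that can eliminate.
- Condensation with DMF dimethyl acetal (toluene, 90 °C) should give (E)-3-(dimethylamino)-1-[2-hydroxy-4,6-dimethoxy-3-prenylphenyl]prop-2-en-1-one F15.
- Warming in acetic acid (60 °C) should close this, with loss of dimethylamine, to 5,7-dimethoxy-8-prenyl-4H-chromen-4-one F16.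
- Rhodium(I)/chiral diene-catalysed asymmetric 1,4-addition of phenylboronic acid (substoichiometric aq. KOH, dioxane, rt), with the ligand enantiomer chosen to deliver phenyl to the face that gives 2S, should convert F16 directly into 22.

## Further compounds

F1 | step 9 | (R)-N-methoxy-N-methyl-3-phenyl-3-(triisopropylsilyloxy)propanamide | CON(C)C(=O)C[C@@H](O[Si](C(C)C)(C(C)C)C(C)C)c1ccccc1
F2 | step 9 | lithium hemiaminal from 9 and F1 (N-silyl carbamate still in place; new centre not defined) | COc1cc(OC)c(C(O[Li])(N(C)OC)C[C@@H](O[Si](C(C)C)(C(C)C)C(C)C)c2ccccc2)c(OC(=O)N(C(C)C)[Si](C)(C)C)c1CC=C(C)C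
F3 | step 9 | 3,5-dimethoxy-2-prenyl-6-[(R)-3-phenyl-3-(triisopropylsilyloxy)propanoyl]phenyl N-isopropylcarbamate | COc1cc(OC)c(C(=O)C[C@@H](O[Si](C(C)C)(C(C)C)C(C)C)c2ccccc2)c(OC(=O)NC(C)C)c1CC=C(C)C
F4 | step 5 | 3,5-dimethoxyphenyl N-isopropylcarbamate | COc1cc(OC)cc(OC(=O)NC(C)C)c1
F5 | step 5 | 3,5-dimethoxyphenyl N-isopropyl-N-(trimethylsilyl)carbamate | COc1cc(OC)cc(OC(=O)N(C(C)C)[Si](C)(C)C)c1
F6 | step 5 | [2-(N-isopropyl-N-trimethylsilylcarbamoyloxy)-4,6-dimethoxyphenyl]lithium | COc1cc(OC)c([Li])c(OC(=O)N(C(C)C)[Si](C)(C)C)c1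
F7 | step 5 | 3,5-dimethoxy-2-(trimethylsilyl)phenyl N-isopropyl-N-(trimethylsilyl)carbamate | COc1cc(OC)c([Si](C)(C)C)c(OC(=O)N(C(C)C)[Si](C)(C)C)c1
F8 | step 5 | 3,5-dimethoxy-2-(trimethylsilyl)phenyl N-isopropylcarbamate | COc1cc(OC)c([Si](C)(C)C)c(OC(=O)NC(C)C)c1
F9 | step 5 | 3,5-dimethoxy-2-(trimethylsilyl)phenol | COc1cc(OC)c([Si](C)(C)C)c(O)c1
F10 | step 5 | 1,5-dimethoxy-3-[(2-methylbut-3-yn-2-yl)oxy]-2-(trimethylsilyl)benzene | COc1cc(OC)c([Si](C)(C)C)c(OC(C)(C)C#C)c1
F11 | step 5 | 1,5-dimethoxy-3-[(2-methylbut-3-en-2-yl)oxy]-2-(trimethylsilyl)benzene | COc1cc(OC)c([Si](C)(C)C)c(OC(C)(C)C=C)c1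
F12 | step 5 | 3,5-dimethoxy-6-prenyl-2-(trimethylsilyl)cyclohexa-2,4-dien-1-one | O=C1C(CC=C(C)C)C(OC)=CC(OC)=C1[Si](C)(C)C
F13 | step 11 | cesium 2-acetoxy-4,6-dimethoxy-3-prenylbenzen-1-ide | COc1cc(OC)[c-]c(OC(C)=O)c1CC=C(C)C.[Cs+]
F14 | step 11 | 1-[2-hydroxy-4,6-dimethoxy-3-prenylphenyl]ethan-1-one | COc1cc(OC)c(C(C)=O)c(O)c1CC=C(C)C
F15 | step 11 | (E)-3-(dimethylamino)-1-[2-hydroxy-4,6-dimethoxy-3-prenylphenyl]prop-2-en-1-one | COc1cc(OC)c(C(=O)/C=C/N(C)C)c(O)c1CC=C(C)C
F16 | step 11 | 5,7-dimethoxy-8-prenyl-4H-chromen-4-one | COc1cc(OC)c2c(c1CC=C(C)C)OC=CC2=O
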